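The 14-membered carbocycle is closed at C5–C6, between the methyl-bearing carbon and the acetoxy carbinol beside the lactone ring. This exploits a hidden symmetry: C14(OAc)–C1(=CH2) and C6(OAc)–C5(CH3), linked by the C2–C4 trimethylene, are both 2-alkyl allylic carbinols, one of them reduced. A symmetric 2,6-diiodohepta-1,6-diene therefore supplies C1–C5 and both branch carbons through two Nozaki–Hiyama–Kishi couplings. The second, intramolecular one turns an open-chain iodoalkene–aldehyde that already carries the cis-fused α-methylene lactone, the C14 acetate and the C10=C11 alkene into the macrocycle, creating the C5–C6 bond and the C6 stereocentre in one operation; directed hydrogenation, inversion and epoxidation complete the target.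

Key step: step 13

Numbering used throughout: ring carbons C1 (bears the exocyclic CH2), C2–C4 (CH2), C5 (CHCH3), C6 (CHOAc), C7 (lactone O–CH), C8 (ring-fusion CH carrying the lactone α-carbon), C9 (CH2), C10 and C11 (epoxide CH and C(CH3)), C12 and C13 (CH2), C14 (CHOAc). The target is (5S,6R,7R,8S,10R,11R,14S) with a cis-fused lactone and a trans epoxide.

Remark: additions to the two α-oxygenated aldehydes (steps 5 and 13) are assumed to follow the polar Felkin–Anh model. The configuration at the lactone α-carbon of the amine adducts 23–26 is not controlled and is erased in step 16.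

Step 1
Reactants: 1 geranyl chloride
Product: 3 (2E)-1-chloro-6,6-dimethoxy-3-methylhex-2-ene, via chloro aldehyde 2 (not isolated)
Conditions: O3 (1 equiv, Sudan Red 7B end point), CH2Cl2, −78 °C; Me2S; then HC(OMe)3, p-TsOH (cat.), 0 → 25 °C
Reagents that add atoms: trimethyl orthoformate COC(OC)OC
Why: Site-selective ozonolysis with reductive work-up cleaves the electron-rich terminal alkene (the 2,3-alkene is deactivated by the allylic chloride) and acid-catalysed acetalisation masks the new C14 aldehyde; no stereocentre is formed and the E-alkene is kept.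

Step 2
Reactants: 3 (2E)-1-chloro-6,6-dimethoxy-3-methylhex-2-ene; 4 prop-2-yn-1-ol
Product: 5 (5E)-9,9-dimethoxy-6-methylnon-5-en-2-yn-1-ol
Conditions: CuI (cat.), K2CO3, NaI (cat.), DMF, 25 °C
Reagents that add atoms: none
Why: Copper-catalysed allyl–alkynyl coupling: the copper acetylide displaces the primary allylic chloride at its unsubstituted terminus (SN2), so the E-trisubstituted alkene is retained and no stereocentre arises.

Step 3
Reactants: 5 (5E)-9,9-dimethoxy-6-methylnon-5-en-2-yn-1-ol
Product: 8 methyl (2E,5E)-2-(hydroxymethyl)-9,9-dimethoxy-6-methylnona-2,5-dienoate, via alkenylmagnesium species 6 (not isolated), via hydroxy acid 7 (not isolated)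
Conditions: i-BuMgBr (2.2 equiv), Cp2TiCl2 (cat.), Et2O, 25 °C; CO2, −20 °C; pH 5 work-up; then Me3SiCHN2, PhMe/MeOH, 0 °C
Reagents that add atoms: carbon dioxide O=C=O; trimethylsilyldiazomethane C[Si](C)(C)C=[N+]=[N-]
Why: Titanocene-catalysed hydromagnesiation of the 2-alkyn-1-ol is syn and places magnesium on the carbon next to the alkoxide; carboxylation with retention and O-methylation give the enoate with the chain cis to CH2OH, the geometry needed for the Z-allyl bromide.

Step 4
Reactants: 8 methyl (2E,5E)-2-(hydroxymethyl)-9,9-dimethoxy-6-methylnona-2,5-dienoate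
Product: 9 methyl (2Z,5E)-2-(bromomethyl)-9,9-dimethoxy-6-methylnona-2,5-dienoate
Conditions: CBr4, PPh3, 2,6-lutidine, CH2Cl2, 0 °C
Reagents that add atoms: carbon tetrabromide BrC(Br)(Br)Br
Why: Appel bromination replaces the primary allylic hydroxyl by bromide in an SN2 process under buffered conditions that spare the acetal; the alkene geometry is unchanged.

Step 5
Reactants: 9 methyl (2Z,5E)-2-(bromomethyl)-9,9-dimethoxy-6-methylnona-2,5-dienoate; 10 (4S)-2,2-dimethyl-1,3-dioxolane-4-carbaldehyde
Product: 12 (4S,5R)-5-[(4S)-2,2-dimethyl-1,3-dioxolan-4-yl]-4-[(2E)-6,6-dimethoxy-3-methylhex-2-en-1-yl]-3-methylideneoxolan-2-one, via open-chain hydroxy ester 11 (not isolated)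
Conditions: In (powder), THF/H2O (pH 7 buffer), 25 °C; then PPTS (cat.), PhH, 50 °C
Reagents that add atoms: none
Why: Indium-mediated Barbier 2-(alkoxycarbonyl)allylation followed by lactonisation: the allylindium with the chain cis to CH2–In reacts at its γ-carbon through a chair transition state to give the C7/C8 syn (cis-lactone) relationship, and Felkin–Anh attack anti to the dioxolane oxygen of 10 sets C7 as R and with it C8 as S.

Step 6
Reactants: 12 lactone dimethyl acetal
Product: 13 (4S,5R)-5-[(4S)-2,2-dimethyl-1,3-dioxolan-4-yl]-3-methylidene-4-[(2E)-3-methyl-6-oxohex-2-en-1-yl]oxolan-2-one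
Conditions: LiBF4, MeCN/H2O (98:2), 25 °C
Reagents that add atoms: water O
Why: Mild Lewis-acid hydrolysis cleaves the acyclic dimethyl acetal, which is far more labile than the cyclic dioxolane ketal, and frees the C14 aldehyde without touching a stereocentre.

Step 7
Reactants: 14 hepta-1,6-diyne
Product: 15 2,6-diiodohepta-1,6-diene
Conditions: NaI, Me3SiCl, H2O, MeCN, 25 °C
Reagents that add atoms: sodium iodide [Na+].[I-]
Why: Markovnikov hydroiodination of both terminal alkynes by HI generated in the flask gives the symmetric bis(2-iodoalkene) linchpin.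

Step 8
Reactants: 13 lactone aldehyde; 15 2,6-diiodohepta-1,6-diene
Product: 16 (4S,5R)-5-[(4S)-2,2-dimethyl-1,3-dioxolan-4-yl]-4-[(2E)-6-hydroxy-11-iodo-3-methyl-7-methylidenedodeca-2,11-dien-1-yl]-3-methylideneoxolan-2-one (both C14 epimers)
Conditions: CrCl2, NiCl2 (cat.), DMSO, 25 °C; 15 in excess
Reagents that add atoms: none
Why: Intermolecular Nozaki–Hiyama–Kishi coupling: one C–I bond of the symmetric diiodide is converted into an alkenylchromium that adds only to the aldehyde, forming C14–C1 with its exocyclic methylene; excess 15 suppresses double coupling and no control is sought at C14 because steps 9 and 10 reset it.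

Step 9
Reactants: 16 allylic alcohol (C14 epimers)
Product: 17 (4S,5R)-5-[(4S)-2,2-dimethyl-1,3-dioxolan-4-yl]-4-[(2E)-11-iodo-3-methyl-7-methylidene-6-oxododeca-2,11-dien-1-yl]-3-methylideneoxolan-2-one
Conditions: Dess–Martin periodinane, NaHCO3, CH2Cl2, 0 °C
Reagents that add atoms: none
Why: Dess–Martin oxidation converts both carbinol epimers into one α-methylene ketone under neutral conditions that leave the acetonide, lactone and C–I bond intact.

Step 10
Reactants: 17 α-methylene ketone
Product: 18 (4S,5R)-5-[(4S)-2,2-dimethyl-1,3-dioxolan-4-yl]-4-[(2E,6S)-6-hydroxy-11-iodo-3-methyl-7-methylidenedodeca-2,11-dien-1-yl]-3-methylideneoxolan-2-one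
Conditions: (R)-1-methyl-3,3-diphenyl-tetrahydro-1H,3H-pyrrolo[1,2-c][1,3,2]oxazaborole (cat.), catecholborane, PhMe, −78 °C
Reagents that add atoms: none
Why: Corey–Bakshi–Shibata reduction: the (R)-oxazaborolidine binds the ketone with the 2-substituted vinyl group as the large substituent and delivers hydride to give the (14S)-carbinol, while catecholborane at low temperature spares alkenes, lactone and iodide.

Step 11
Reactants: 18 (14S)-allylic alcohol
Product: 19 (4S,5R)-4-[(2E,6S)-6-acetoxy-11-iodo-3-methyl-7-methylidenedodeca-2,11-dien-1-yl]-5-[(4S)-2,2-dimethyl-1,3-dioxolan-4-yl]-3-methylideneoxolan-2-one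
Conditions: Ac2O, pyridine, DMAP (cat.), CH2Cl2, 0 → 25 °C
Reagents that add atoms: acetic anhydride CC(=O)OC(C)=O
Why: Standard O-acylation installs the final C14 acetate with retention at C14.

Step 12
Reactants: 19 acetonide acetate
Product: 21 (2R,3S)-3-[(2E,6S)-6-acetoxy-11-iodo-3-methyl-7-methylidenedodeca-2,11-dien-1-yl]-4-methylidene-5-oxooxolane-2-carbaldehyde, via diol 20 (not isolated)
Conditions: H5IO6, EtOAc, 0 → 25 °C
Reagents that add atoms: none
Why: Periodic acid hydrolyses the terminal acetonide and cleaves the resulting 1,2-diol in one pot (glycol cleavage), unveiling the C6 aldehyde with C7 untouched.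

Step 13
Reactants: 21 iodoalkene aldehyde
Product: 22 macrocyclic allylic alcohol (6S,7R,8S,10E,14S): 14-acetoxy-6-hydroxy-11-methyl-1,5-dimethylidenecyclotetradec-10-ene cis-fused at C7–C8 to an α-methylene-γ-butyrolactone (O on C7)
Conditions: CrCl2 (excess), NiCl2 (cat.), DMSO/THF, high dilution (ca. 2 mM), slow addition, 25 °C
Reagents that add atoms: none
Why: NiCl2 is reduced in the flask to zerovalent nickel, which inserts into the C5–I bond of the 2-iodoalkene; transmetalation to chromium gives an alkenyl–trivalent-chromium species that adds to the C6 aldehyde, and the chromium alkoxide is hydrolysed on work-up. The closest known reaction type is the Nozaki–Hiyama–Kishi macrocyclisation of ω-iodoalkenyl aldehydes. One ring is closed, the 14-membered carbocycle, in a 14-exo-trig mode (C5 attacks the C6 carbonyl, whose oxygen stays outside the ring). The new C6 stereocentre is controlled by the adjacent C7–O bond of the cis-lactone: polar Felkin–Anh attack anti to that oxygen should give the (6S)-carbinol, the epimer wanted here because step 14 uses it to direct hydrogen and step 15 inverts it. The step needs cyclisation to outrun oligomerisation and addition to occur only at the aldehyde; high dilution with slow addition, the sp2 centres at C1, C10 and C11 plus the lactone that pre-fold the chain, and the mild non-basic alkenylchromium (inert to lactone, acetate and acrylate) should secure this.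

Step 14
Reactants: 22 macrocyclic allylic alcohol
Product: 24 amino alcohol (5S,6S,7R,8S,10E,14S): 14-acetoxy-6-hydroxy-5,11-dimethyl-1-methylidenecyclotetradec-10-ene cis-fused at C7–C8 to an α-(dimethylaminomethyl)-γ-butyrolactone, via Mannich base 23 (not isolated)
Conditions: Me2NH, THF/MeOH, 0 °C, then evaporation; Ru(OAc)2(BINAP) (cat., the matched enantiomer), H2 (50 atm), MeOH, 25 °C
Reagents that add atoms: dimethylamine CNC
Why: Aza-Michael addition of dimethylamine masks the α-methylene lactone, and hydroxyl-directed hydrogenation with the ruthenium–BINAP diacetate, which reduces only alkenes beside a coordinating hydroxyl (the C1 methylene next to the acetate and C10=C11 are spared), adds hydrogen to C5 from the face of the (6S)-OH in the A(1,2)-strain-minimised conformer to give the 5,6-anti product with C5 as S; the ligand enantiomer is chosen so that it binds this face of the O–C–C=C unit.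

Step 15
Reactants: 24 amino alcohol
Product: 25 amino diacetate (5S,6R,7R,8S,10E,14S): 6,14-diacetoxy-5,11-dimethyl-1-methylidenecyclotetradec-10-ene cis-fused at C7–C8 to an α-(dimethylaminomethyl)-γ-butyrolactone
Conditions: AcOH, PPh3, DIAD, PhMe, 0 → 25 °C
Reagents that add atoms: acetic acid CC(=O)O
Why: Mitsunobu reaction: the (6S)-alkoxyphosphonium is displaced by acetate in an SN2 process, so C6 is inverted to R and acetylated in one operation.

Step 16
Reactants: 25 amino diacetate
Product: 27 triene diacetate (5S,6R,7R,8S,10E,14S): 6,14-diacetoxy-5,11-dimethyl-1-methylidenecyclotetradec-10-ene cis-fused at C7–C8 to an α-methylene-γ-butyrolactone, via ammonium iodide 26 (not isolated)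
Conditions: MeI, MeCN, 25 °C; then aq. NaHCO3, EtOAc, 25 °C
Reagents that add atoms: none
Why: Exhaustive N-methylation followed by mild-base E1cB (Hofmann-type) elimination of trimethylamine regenerates the α-methylene lactone; the acetates tolerate bicarbonate and no stereocentre of the target is touched.

Step 17
Reactants: 27 triene diacetate
Product: 28 CNP0323853.2 (5S,6R,7R,8S,10R,11R,14S)
Conditions: 1,2:4,5-di-O-isopropylidene-β-D-erythro-2,3-hexodiulo-2,6-pyranose (0.3 equiv), KHSO5 (as 2KHSO5·KHSO4·K2SO4), K2CO3, Bu4NHSO4, MeCN/CH2(OMe)2/aq. Na2B4O7 buffer, 0 °C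
Reagents that add atoms: potassium peroxymonosulfate [K+].[O-]S(=O)(=O)OO
Why: Shi epoxidation: the chiral dioxirane reacts fastest with the only electron-rich trisubstituted alkene (the 1,1-disubstituted alkene beside the acetate and the acrylate are poor substrates) through a spiro transition state, and the D-fructose-derived ketone should deliver oxygen to the face that gives the (10R,11R)-trans-epoxide.

Compound list
1 | geranyl chloride, (2E)-1-chloro-3,7-dimethylocta-2,6-diene | CC(C)=CCC/C(C)=C/CCl | starting material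
2 | (4E)-6-chloro-4-methylhex-4-enal | O=CCC/C(C)=C/CCl | intermediate (not isolated)
3 | (2E)-1-chloro-6,6-dimethoxy-3-methylhex-2-ene | COC(OC)CC/C(C)=C/CCl | intermediate
4 | prop-2-yn-1-ol | OCC#C | starting material
5 | (5E)-9,9-dimethoxy-6-methylnon-5-en-2-yn-1-ol | OCC#CC/C=C(C)/CCC(OC)OC | intermediate
6 | bromomagnesium alkoxide of (2E,5E)-2-(bromomagnesio)-9,9-dimethoxy-6-methylnona-2,5-dien-1-ol (Mg trans to the chain) | COC(OC)CC/C(C)=C/C/C=C(\CO[Mg]Br)[Mg]Br | intermediate (not isolated)
7 | (2E,5E)-2-(hydroxymethyl)-9,9-dimethoxy-6-methylnona-2,5-dienoic acid | OC(=O)/C(CO)=C/C/C=C(C)/CCC(OC)OC | intermediate (not isolated)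
8 | methyl (2E,5E)-2-(hydroxymethyl)-9,9-dimethoxy-6-methylnona-2,5-dienoate | COC(=O)/C(CO)=C/C/C=C(C)/CCC(OC)OC | intermediate
9 | methyl (2Z,5E)-2-(bromomethyl)-9,9-dimethoxy-6-methylnona-2,5-dienoate | COC(=O)/C(CBr)=C/C/C=C(C)/CCC(OC)OC | intermediate
10 | (4S)-2,2-dimethyl-1,3-dioxolane-4-carbaldehyde (L-glyceraldehyde acetonide) | O=C[C@@H]1COC(C)(C)O1 | starting material
11 | methyl (3S,5E)-3-[(R)-[(4S)-2,2-dimethyl-1,3-dioxolan-4-yl](hydroxy)methyl]-9,9-dimethoxy-6-methyl-2-methylidenenon-5-enoate | COC(=O)C(=C)[C@H](C/C=C(C)/CCC(OC)OC)[C@@H](O)[C@@H]1COC(C)(C)O1 | intermediate (not isolated)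
12 | (4S,5R)-5-[(4S)-2,2-dimethyl-1,3-dioxolan-4-yl]-4-[(2E)-6,6-dimethoxy-3-methylhex-2-en-1-yl]-3-methylideneoxolan-2-one | CC1(C)OC[C@H](O1)[C@@H]2OC(=O)C(=C)[C@@H]2C/C=C(C)/CCC(OC)OC | intermediate
13 | (4S,5R)-5-[(4S)-2,2-dimethyl-1,3-dioxolan-4-yl]-3-methylidene-4-[(2E)-3-methyl-6-oxohex-2-en-1-yl]oxolan-2-one | CC1(C)OC[C@H](O1)[C@@H]2OC(=O)C(=C)[C@@H]2C/C=C(C)/CCC=O | intermediate
14 | hepta-1,6-diyne | C#CCCCC#C | starting material
15 | 2,6-diiodohepta-1,6-diene | C=C(I)CCCC(I)=C | intermediate
16 | (4S,5R)-5-[(4S)-2,2-dimethyl-1,3-dioxolan-4-yl]-4-[(2E)-6-hydroxy-11-iodo-3-methyl-7-methylidenedodeca-2,11-dien-1-yl]-3-methylideneoxolan-2-one (both C14 epimers) | CC1(C)OC[C@H](O1)[C@@H]2OC(=O)C(=C)[C@@H]2C/C=C(C)/CCC(O)C(=C)CCCC(I)=C | intermediate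
17 | (4S,5R)-5-[(4S)-2,2-dimethyl-1,3-dioxolan-4-yl]-4-[(2E)-11-iodo-3-methyl-7-methylidene-6-oxododeca-2,11-dien-1-yl]-3-methylideneoxolan-2-one | CC1(C)OC[C@H](O1)[C@@H]2OC(=O)C(=C)[C@@H]2C/C=C(C)/CCC(=O)C(=C)CCCC(I)=C | intermediate
18 | (4S,5R)-5-[(4S)-2,2-dimethyl-1,3-dioxolan-4-yl]-4-[(2E,6S)-6-hydroxy-11-iodo-3-methyl-7-methylidenedodeca-2,11-dien-1-yl]-3-methylideneoxolan-2-one | CC1(C)OC[C@H](O1)[C@@H]2OC(=O)C(=C)[C@@H]2C/C=C(C)/CC[C@H](O)C(=C)CCCC(I)=C | intermediate
19 | (4S,5R)-4-[(2E,6S)-6-acetoxy-11-iodo-3-methyl-7-methylidenedodeca-2,11-dien-1-yl]-5-[(4S)-2,2-dimethyl-1,3-dioxolan-4-yl]-3-methylideneoxolan-2-one | CC1(C)OC[C@H](O1)[C@@H]2OC(=O)C(=C)[C@@H]2C/C=C(C)/CC[C@H](OC(C)=O)C(=C)CCCC(I)=C | intermediate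
20 | (4S,5R)-4-[(2E,6S)-6-acetoxy-11-iodo-3-methyl-7-methylidenedodeca-2,11-dien-1-yl]-5-[(1S)-1,2-dihydroxyethyl]-3-methylideneoxolan-2-one | OC[C@H](O)[C@@H]1OC(=O)C(=C)[C@@H]1C/C=C(C)/CC[C@H](OC(C)=O)C(=C)CCCC(I)=C | intermediate (not isolated)
21 | (2R,3S)-3-[(2E,6S)-6-acetoxy-11-iodo-3-methyl-7-methylidenedodeca-2,11-dien-1-yl]-4-methylidene-5-oxooxolane-2-carbaldehyde | O=C[C@@H]1OC(=O)C(=C)[C@@H]1C/C=C(C)/CC[C@H](OC(C)=O)C(=C)CCCC(I)=C | intermediate
22 | macrocyclic allylic alcohol (6S,7R,8S,10E,14S): 14-acetoxy-6-hydroxy-11-methyl-1,5-dimethylidenecyclotetradec-10-ene cis-fused at C7–C8 to an α-methylene-γ-butyrolactone (O on C7) | C=C1CCCC(=C)[C@H](O)[C@@H]2OC(=O)C(=C)[C@@H]2C/C=C(C)/CC[C@@H]1OC(C)=O | intermediate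
23 | Mannich base of 22 (6S,7R,8S,10E,14S): lactone α-carbon bears H and CH2NMe2, configuration not controlled | C=C1CCCC(=C)[C@H](O)[C@@H]2OC(=O)C(CN(C)C)[C@@H]2C/C=C(C)/CC[C@@H]1OC(C)=O | intermediate (not isolated)
24 | amino alcohol (5S,6S,7R,8S,10E,14S): 14-acetoxy-6-hydroxy-5,11-dimethyl-1-methylidenecyclotetradec-10-ene cis-fused to an α-(dimethylaminomethyl)-γ-butyrolactone | C=C1CCC[C@H](C)[C@H](O)[C@@H]2OC(=O)C(CN(C)C)[C@@H]2C/C=C(C)/CC[C@@H]1OC(C)=O | intermediate
25 | amino diacetate (5S,6R,7R,8S,10E,14S): 6,14-diacetoxy-5,11-dimethyl-1-methylidenecyclotetradec-10-ene cis-fused to an α-(dimethylaminomethyl)-γ-butyrolactone | C=C1CCC[C@H](C)[C@@H](OC(C)=O)[C@@H]2OC(=O)C(CN(C)C)[C@@H]2C/C=C(C)/CC[C@@H]1OC(C)=O | intermediate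
26 | trimethylammonium iodide of 25 | C=C1CCC[C@H](C)[C@@H](OC(C)=O)[C@@H]2OC(=O)C(C[N+](C)(C)C)[C@@H]2C/C=C(C)/CC[C@@H]1OC(C)=O.[I-] | intermediate (not isolated)
27 | triene diacetate (5S,6R,7R,8S,10E,14S): 6,14-diacetoxy-5,11-dimethyl-1-methylidenecyclotetradec-10-ene cis-fused to an α-methylene-γ-butyrolactone | C=C1CCC[C@H](C)[C@@H](OC(C)=O)[C@@H]2OC(=O)C(=C)[C@@H]2C/C=C(C)/CC[C@@H]1OC(C)=O | intermediate
28 | CNP0323853.2, (5S,6R,7R,8S,10R,11R,14S)-6,14-diacetoxy-10,11-epoxy-5,11-dimethyl-1-methylidenecyclotetradecane cis-fused at C7–C8 to an α-methylene-γ-butyrolactone | C=C1CCC[C@H](C)[C@@H](OC(C)=O)[C@@H]2OC(=O)C(=C)[C@@H]2C[C@H]2O[C@]2(C)CC[C@@H]1OC(C)=O | target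

Total step count: 17. Longest linear sequence: 16 steps (steps 1–6 and 8–17 from geranyl chloride; step 7 makes the linchpin).

Steps most likely to fail

Step 13 (macrocyclisation). The attack of the alkenylchromium on the C6 aldehyde may show poor facial selectivity inside the forming ring, or favour the 6R face, and intermolecular coupling may compete. The fallback for the stereochemical part no longer relies on the C–C bond formation for C6. It sets out from the (6R)-epimer of 22, macrocyclic allylic alcohol F1, which would accompany 22. A Mitsunobu reaction with formic acid (PPh3, DIAD, PhMe) inverts it to the (6S)-formate F2, and mild methanolysis (KHCO3 cat., MeOH, 0 °C) comes back to the route at 22.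

Step 14 (directed hydrogenation). Hydrogen may also be delivered to the C1 methylene, or to the wrong face of the C5 methylene if the ring overrides the acyclic model. The fallback abandons alkene hydrogenation and sets out from 22. Dess–Martin oxidation gives the macrocyclic α-methylene ketone F3. Catecholborane then performs a conjugate reduction that is specific for s-cis enones and leaves the lactone acrylate and isolated alkenes alone. Hydrolysis and equilibration of the α-methyl centre with DBU give the (5S)-methyl ketone F4. Luche reduction (NaBH4, CeCl3, MeOH, −78 °C; Felkin–Anh, anti to the C7–O bond) gives the (5S,6R)-alcohol F5. Acetylation (Ac2O, pyridine, DMAP) comes back to the route at 27, so steps 14–16 are bypassed.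

Step 15 (Mitsunobu inversion). The hindered C6 carbinol, flanked by C5 and the lactone carbon C7, may resist activation or eliminate. The fallback replaces inversion by an oxidation–reduction sequence and sets out from 24. Buffered Dess–Martin oxidation gives the amino ketone F6. NaBH4 in MeOH at −78 °C, with Felkin–Anh attack anti to the C7–O bond, gives the (6R)-amino alcohol F7. Acetylation (Ac2O, pyridine, DMAP) comes back to the route at 25.

Further compounds
F1 | step 13 | (6R)-epimer of 22, macrocyclic allylic alcohol (6R,7R,8S,10E,14S) | C=C1CCCC(=C)[C@@H](O)[C@@H]2OC(=O)C(=C)[C@@H]2C/C=C(C)/CC[C@@H]1OC(C)=O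
F2 | step 13 | (6S)-formate of 22 | C=C1CCCC(=C)[C@H](OC=O)[C@@H]2OC(=O)C(=C)[C@@H]2C/C=C(C)/CC[C@@H]1OC(C)=O
F3 | step 14 | C6 ketone of 22, macrocyclic α-methylene ketone (7R,8S,10E,14S) | C=C1CCCC(=C)C(=O)[C@@H]2OC(=O)C(=C)[C@@H]2C/C=C(C)/CC[C@@H]1OC(C)=O
F4 | step 14 | (5S)-5-methyl C6 ketone (5S,7R,8S,10E,14S) with intact α-methylene lactone | C=C1CCC[C@H](C)C(=O)[C@@H]2OC(=O)C(=C)[C@@H]2C/C=C(C)/CC[C@@H]1OC(C)=O
F5 | step 14 | (5S,6R)-6-hydroxy compound, the 6-deacetyl form of 27 | C=C1CCC[C@H](C)[C@@H](O)[C@@H]2OC(=O)C(=C)[C@@H]2C/C=C(C)/CC[C@@H]1OC(C)=O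
F6 | step 15 | C6 ketone of 24, amino ketone (5S,7R,8S,10E,14S) | C=C1CCC[C@H](C)C(=O)[C@@H]2OC(=O)C(CN(C)C)[C@@H]2C/C=C(C)/CC[C@@H]1OC(C)=O
F7 | step 15 | (6R)-epimer of 24, amino alcohol (5S,6R,7R,8S,10E,14S) | C=C1CCC[C@H](C)[C@@H](O)[C@@H]2OC(=O)C(CN(C)C)[C@@H]2C/C=C(C)/CC[C@@H]1OC(C)=O
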